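**Plan**

- Retrosynthesis: cut the stilbene C=C (Horner–Wadsworth–Emmons), then the O1–C2 bond of furan ring 2 (cationic ring closure), then four bonds of ring C in one benzannulation that joins two chiral fragments.
- Enabling feature: ring C, the central benzene, carries in sequence C2 of dihydrobenzofuran 1, the ring oxygen of furan 2, C3 of furan 2 and the C4 hydroxyl. This is a resorcinol with a carbon substituent between its two oxygens, the pattern a vinylketene plus siloxyalkyne benzannulation delivers, with the two oxygens differentiated (free OH and O-silyl).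
- Forward order: ring B with dihydrobenzofuran 1 is built first (coumarin, conjugate arylation, ring contraction) and extended to a diazo enone. The furan 2 side chain is carried by a chiral siloxyalkyne. Ring C is then formed between them, furan ring 2 closes, the stilbene arm is attached and all ethers are cleaved.
- Stereochemistry: C3 of dihydrobenzofuran 1 comes from a rhodium/(R)-SEGPHOS conjugate arylation, and C2 is set trans to it under thermodynamic control in the ring contraction. C3 of furan 2 comes from an Evans syn aldol, and C2 of furan 2 is set trans by the C3 centre in the cationic closure.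

Key step: step 16

Remark: the carbinol carbon of the alkyne side chain is ionised when furan ring 2 closes, so the syn aldol diastereomer is carried as formed. Some CIP labels change along the route only because substituent priorities change; the spatial arrangement does not.

**Fragment 1: diazo enone 19**

Step 1
Reactants: 1 4-bromo-3,5-dihydroxybenzoic acid
Product: 2 methyl 4-bromo-3,5-dihydroxybenzoate
Conditions: MeOH, H2SO4 (cat.), reflux
Reagents that add atoms: methanol, CO
Why: Fischer esterification of a benzoic acid, which leaves the phenols and the aryl bromide untouched.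

Step 2
Reactants: 2 methyl 4-bromo-3,5-dihydroxybenzoate; 3 methyl acrylate
Product: 5 methyl 5-hydroxy-2-oxo-2H-chromene-7-carboxylate, via hydroxycinnamate 4 (not isolated)
Conditions: Pd(OAc)2 (5 mol %), P(o-tol)3, Et3N, DMF, 110 °C; then n-Bu3P (20 mol %), MeOH, 70 °C
Reagents that add atoms: none
Why: Heck reaction gives the (E)-cinnamate, and phosphine-catalysed E-to-Z isomerisation with lactonisation then closes the coumarin onto either of the two equivalent phenols, so no regiochemical question arises.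

Step 3
Reactants: 5 methyl 5-hydroxy-2-oxo-2H-chromene-7-carboxylate
Product: 6 methyl 5-methoxy-2-oxo-2H-chromene-7-carboxylate
Conditions: MeI, K2CO3, acetone, reflux
Reagents that add atoms: iodomethane, CI
Why: Williamson O-methylation of the remaining phenol under weakly basic anhydrous conditions that do not open the coumarin lactone.

Step 4
Reactants: 6 methyl 5-methoxy-2-oxo-2H-chromene-7-carboxylate; 7 3,5-dimethoxyphenylboronic acid
Product: 8 methyl (4R)-4-(3,5-dimethoxyphenyl)-5-methoxy-2-oxo-3,4-dihydro-2H-chromene-7-carboxylate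
Conditions: 7 (5 equiv), Rh(acac)(C2H4)2 (3 mol %), (R)-SEGPHOS, dioxane/H2O 10:1, 60 °C
Reagents that add atoms: none
Why: Hayashi–Miyaura rhodium-catalysed asymmetric 1,4-addition of an arylboronic acid to a coumarin, in which the (R)-SEGPHOS-bound aryl–rhodium species should add to the C4 face that gives the (4R) lactone, as this ligand does with unhindered coumarins.

Step 5
Reactants: 8 methyl (4R)-4-(3,5-dimethoxyphenyl)-5-methoxy-2-oxo-3,4-dihydro-2H-chromene-7-carboxylate
Product: 10 methyl (3S,4R)-3-bromo-4-(3,5-dimethoxyphenyl)-5-methoxy-2-oxo-3,4-dihydro-2H-chromene-7-carboxylate, via lithium enolate 9 (not isolated)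
Conditions: LiN(SiMe3)2 (1.05 equiv), THF, −78 °C; NBS, −78 °C; aq NH4Cl
Reagents that add atoms: lithium bis(trimethylsilyl)amide, [Li]N([Si](C)(C)C)[Si](C)(C)C (lithium of 9 only); N-bromosuccinimide, O=C1CCC(=O)N1Br
Why: Electrophilic α-bromination of the lactone enolate, which should take bromine on the face opposite the C4 aryl group to give the 3,4-trans bromide (this centre is in any case corrected in step 6).

Step 6
Reactants: 10 methyl (3S,4R)-3-bromo-4-(3,5-dimethoxyphenyl)-5-methoxy-2-oxo-3,4-dihydro-2H-chromene-7-carboxylate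
Product: 12 dimethyl (2R,3R)-3-(3,5-dimethoxyphenyl)-4-methoxy-2,3-dihydro-1-benzofuran-2,6-dicarboxylate, via bromo ester phenoxide 11 (not isolated)
Conditions: NaOMe (1.5 equiv), MeOH, 0 °C → rt
Reagents that add atoms: sodium methoxide, C[O-].[Na+]
Why: Ring contraction of a 3-halodihydrocoumarin: methoxide opens the aryl lactone and the freed phenoxide displaces the α-bromide in a 5-exo-tet Williamson closure with inversion, giving the 2,3-trans ester, which the fixed C3 centre also favours on equilibration of the epimerisable C2 in NaOMe/MeOH.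

Step 7
Reactants: 12 dimethyl (2R,3R)-3-(3,5-dimethoxyphenyl)-4-methoxy-2,3-dihydro-1-benzofuran-2,6-dicarboxylate
Product: 13 methyl (2R,3R)-3-(3,5-dimethoxyphenyl)-2-(hydroxymethyl)-4-methoxy-2,3-dihydro-1-benzofuran-6-carboxylate
Conditions: NaBH4, MeOH/THF, 0 °C → rt
Reagents that add atoms: none
Why: Chemoselective borohydride reduction, since the α-aryloxy ester is activated toward NaBH4 whereas the methyl benzoate is not reduced under these conditions.

Step 8
Reactants: 13 methyl (2R,3R)-3-(3,5-dimethoxyphenyl)-2-(hydroxymethyl)-4-methoxy-2,3-dihydro-1-benzofuran-6-carboxylate; 14 1-(triphenylphosphoranylidene)propan-2-one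
Product: 16 methyl (2S,3R)-3-(3,5-dimethoxyphenyl)-4-methoxy-2-[(E)-3-oxobut-1-enyl]-2,3-dihydro-1-benzofuran-6-carboxylate, via aldehyde 15 (not isolated)
Conditions: IBX, 14 (1.5 equiv), DMSO, rt
Reagents that add atoms: none
Why: Tandem IBX oxidation and Wittig olefination with a stabilised ylide gives the (E)-enone and consumes the epimerisable α-aryloxy aldehyde as it forms.

Step 9
Reactants: 16 methyl (2S,3R)-3-(3,5-dimethoxyphenyl)-4-methoxy-2-[(E)-3-oxobut-1-enyl]-2,3-dihydro-1-benzofuran-6-carboxylate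
Product: 19 methyl (2S,3R)-2-[(E)-4-diazo-3-oxobut-1-enyl]-3-(3,5-dimethoxyphenyl)-4-methoxy-2,3-dihydro-1-benzofuran-6-carboxylate, via lithium dienolate 17 (not isolated), via trifluoroacetyl diketone 18 (not isolated)
Conditions: LiN(SiMe3)2, THF, −78 °C; CF3CO2CH2CF3; dilute HCl wash; then 4-acetamidobenzenesulfonyl azide, Et3N, H2O (1 equiv), MeCN, rt
Reagents that add atoms: lithium bis(trimethylsilyl)amide, [Li]N([Si](C)(C)C)[Si](C)(C)C (lithium of 17 only); 2,2,2-trifluoroethyl trifluoroacetate, O=C(OCC(F)(F)F)C(F)(F)F (trifluoroacetyl group of 18 only); 4-acetamidobenzenesulfonyl azide, CC(=O)Nc1ccc(cc1)S(=O)(=O)N=[N+]=[N-]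
Why: Detrifluoroacetylative diazo transfer (Claisen trifluoroacetylation of the kinetic methyl-ketone enolate, then Regitz diazo transfer with loss of the trifluoroacetyl group) is the standard access to α′-diazo enones and leaves the benzoate and both ring centres alone.

**Fragment 2: siloxyalkyne 33**

Step 10
Reactants: 20 (3,5-dimethoxyphenyl)acetic acid; 21 (S)-4-benzyl-1,3-oxazolidin-2-one
Product: 23 (4S)-4-benzyl-3-[2-(3,5-dimethoxyphenyl)acetyl]-1,3-oxazolidin-2-one, via mixed anhydride 22 (not isolated)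
Conditions: t-BuCOCl, Et3N, THF, −20 °C; then LiCl, 21, rt
Reagents that add atoms: pivaloyl chloride, CC(C)(C)C(Cl)=O (pivaloyl group of 22 only)
Why: N-acylation of the oxazolidinone through the mixed pivalic anhydride with LiCl/Et3N activation is a routine one-flask preparation of Evans imides from arylacetic acids.

Step 11
Reactants: 23 (4S)-4-benzyl-3-[2-(3,5-dimethoxyphenyl)acetyl]-1,3-oxazolidin-2-one; 24 2,4-dimethoxybenzaldehyde
Product: 26 (4S)-4-benzyl-3-[(2S,3S)-3-(2,4-dimethoxyphenyl)-2-(3,5-dimethoxyphenyl)-3-hydroxypropanoyl]-1,3-oxazolidin-2-one, via boron enolate 25 (not isolated)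
Conditions: n-Bu2BOTf, i-Pr2NEt, CH2Cl2, −78 → 0 °C; 24, −78 → 0 °C; then pH 7 buffer, MeOH, H2O2
Reagents that add atoms: dibutylboron triflate, CCCCB(CCCC)OS(=O)(=O)C(F)(F)F (boron of 25 only)
Why: Evans syn aldol reaction, in which the (Z)-boron enolate reacts through a closed chair transition state on the face opposite the benzyl group of the (S)-auxiliary and so sets the aryl-bearing centre (the future C3 of furan ring 2) together with the syn carbinol.

Step 12
Reactants: 26 (4S)-4-benzyl-3-[(2S,3S)-3-(2,4-dimethoxyphenyl)-2-(3,5-dimethoxyphenyl)-3-hydroxypropanoyl]-1,3-oxazolidin-2-one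
Product: 27 (4S)-4-benzyl-3-[(2S,3S)-3-[tert-butyl(dimethyl)silyl]oxy-3-(2,4-dimethoxyphenyl)-2-(3,5-dimethoxyphenyl)propanoyl]-1,3-oxazolidin-2-one
Conditions: TBSOTf, 2,6-lutidine, CH2Cl2, −78 → 0 °C
Reagents that add atoms: tert-butyldimethylsilyl triflate, CC(C)(C)[Si](C)(C)OS(=O)(=O)C(F)(F)F
Why: Silylation of the hindered benzylic alcohol with a silyl triflate and 2,6-lutidine blocks retro-aldol cleavage and avoids free acid that would ionise the electron-rich benzylic position.

Step 13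
Reactants: 27 (4S)-4-benzyl-3-[(2S,3S)-3-[tert-butyl(dimethyl)silyl]oxy-3-(2,4-dimethoxyphenyl)-2-(3,5-dimethoxyphenyl)propanoyl]-1,3-oxazolidin-2-one
Product: 28 (2R,3S)-3-[tert-butyl(dimethyl)silyl]oxy-3-(2,4-dimethoxyphenyl)-2-(3,5-dimethoxyphenyl)propan-1-ol
Conditions: LiBH4, MeOH (1 equiv), Et2O, 0 °C
Reagents that add atoms: none
Why: Reductive removal of the Evans auxiliary with LiBH4 gives the primary alcohol without enolising the α-aryl centre and returns the oxazolidinone.

Step 14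
Reactants: 28 (2R,3S)-3-[tert-butyl(dimethyl)silyl]oxy-3-(2,4-dimethoxyphenyl)-2-(3,5-dimethoxyphenyl)propan-1-ol
Product: 30 tert-butyl{[(1S,2S)-4,4-dibromo-1-(2,4-dimethoxyphenyl)-2-(3,5-dimethoxyphenyl)but-3-enyl]oxy}dimethylsilane, via aldehyde 29 (not isolated)
Conditions: Dess–Martin periodinane, pyridine, CH2Cl2, 0 °C; filter; then CBr4, PPh3, 2,6-lutidine, CH2Cl2, 0 °C
Reagents that add atoms: carbon tetrabromide, BrC(Br)(Br)Br
Why: Dess–Martin oxidation followed at once by Ramirez dibromo-olefination (first stage of the Corey–Fuchs sequence) under buffered, non-enolising conditions homologates the configurationally labile α-aryl aldehyde before it can epimerise.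

Step 15
Reactants: 30 tert-butyl{[(1S,2S)-4,4-dibromo-1-(2,4-dimethoxyphenyl)-2-(3,5-dimethoxyphenyl)but-3-enyl]oxy}dimethylsilane
Product: 33 tert-butyl{[(1S,2R)-1-(2,4-dimethoxyphenyl)-2-(3,5-dimethoxyphenyl)-4-[tri(propan-2-yl)silyloxy]but-3-ynyl]oxy}dimethylsilane, via lithium acetylide 31 (not isolated), via lithium ynolate 32 (not isolated)
Conditions: n-BuLi (2.1 equiv), THF, −78 °C; LiOOt-Bu (from t-BuOOH and LiN(SiMe3)2), −78 → 0 °C; i-Pr3SiOTf, −78 °C
Reagents that add atoms: n-butyllithium, [Li]CCCC (lithium of 31 only); lithium tert-butyl peroxide, [Li]OOC(C)(C)C; triisopropylsilyl triflate, CC(C)[Si](OS(=O)(=O)C(F)(F)F)(C(C)C)C(C)C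
Why: The second stage of the Corey–Fuchs sequence (bromine–lithium exchange and Fritsch–Buttenberg–Wiechell rearrangement) gives the lithium acetylide, electrophilic oxygen transfer from the lithium peroxide converts it into the ynolate, and the bulky silyl triflate silylates the ynolate on oxygen, none of which touches the propargylic centre.

**Key step**

Step 16
Reactants: 19 methyl (2S,3R)-2-[(E)-4-diazo-3-oxobut-1-enyl]-3-(3,5-dimethoxyphenyl)-4-methoxy-2,3-dihydro-1-benzofuran-6-carboxylate; 33 tert-butyl{[(1S,2R)-1-(2,4-dimethoxyphenyl)-2-(3,5-dimethoxyphenyl)-4-[tri(propan-2-yl)silyloxy]but-3-ynyl]oxy}dimethylsilane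
Product: 38 methyl (2R,3R)-2-{3-[(1R,2S)-2-[tert-butyl(dimethyl)silyl]oxy-2-(2,4-dimethoxyphenyl)-1-(3,5-dimethoxyphenyl)ethyl]-2-hydroxy-4-[tri(propan-2-yl)silyloxy]phenyl}-3-(3,5-dimethoxyphenyl)-4-methoxy-2,3-dihydro-1-benzofuran-6-carboxylate, via vinylketene 34 (not isolated), via vinylcyclobutenone 35 (not isolated), via dienylketene 36 (not isolated), via cyclohexadienone 37 (not isolated)
Conditions: 19 (1.0 equiv), 33 (1.2 equiv), hν (300 nm), ClCH2CH2Cl, rt; then 80 °C
Reagents that add atoms: none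
Why: Light expels N2 from 19 and the Wolff shift of the vinyl group gives vinylketene 34, which adds siloxyalkyne 33 in a [2+2] cycloaddition to vinylcyclobutenone 35; four-electron conrotatory opening gives dienylketene 36, six-electron disrotatory electrocyclisation gives cyclohexadienone 37, and tautomerisation gives phenol 38, the thermal stages being completed by the warming period. The closest known reaction is the Danheiser benzannulation in its photochemical Wolff variant with siloxyalkynes, which delivers resorcinol monosilyl ethers. Ring C is the only ring closed, by 6π electrocyclisation of the dienylketene, and four of its bonds are new (in furan ring 2 numbering: C5–C6 from the Wolff shift, C4–C5 and C3a–C7a from the [2+2] addition, C7–C7a from the electrocyclisation). No stereocentre is created, because the sp3 carbons of 35 and 37 vanish on ring opening and aromatisation, and the three existing centres should survive because the medium is neutral and free of base. The selectivity required is regiochemical and rests on the polarity of the partners: the alkyne carbon bearing the side chain is the nucleophilic β-carbon of the ynol ether and bonds to the electrophilic ketene carbonyl carbon, so the chiral chain lands between the new free hydroxyl and the silyloxy group. A slight excess of 33 keeps the ketene from acylating the product phenol.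

**End game**

Step 17
Reactants: 38 ring C phenol (name as in step 16)
Product: 40 methyl (2R,3R)-2-[(2R,3R)-2-(2,4-dimethoxyphenyl)-3-(3,5-dimethoxyphenyl)-4-[tri(propan-2-yl)silyloxy]-2,3-dihydro-1-benzofuran-7-yl]-3-(3,5-dimethoxyphenyl)-4-methoxy-2,3-dihydro-1-benzofuran-6-carboxylate, via benzylic cation 39 (not isolated)
Conditions: CF3CO2H (5 equiv), CH2Cl2, −20 → 0 °C
Reagents that add atoms: none
Why: Acid ionises the 2,4-dimethoxybenzylic silyl ether to a para-quinone-methide-type cation that the adjacent free phenol captures in a 5-exo cationic cycloetherification, with the new C2 centre set trans to the C3 aryl group by approach anti to it and by reversibility, while the silylated oxygen on the other side of the chain cannot compete.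

Step 18
Reactants: 40 bis-dihydrobenzofuran methyl ester (name as in step 17)
Product: 41 {(2R,3R)-2-[(2R,3R)-2-(2,4-dimethoxyphenyl)-3-(3,5-dimethoxyphenyl)-4-[tri(propan-2-yl)silyloxy]-2,3-dihydro-1-benzofuran-7-yl]-3-(3,5-dimethoxyphenyl)-4-methoxy-2,3-dihydro-1-benzofuran-6-yl}methanol
Conditions: i-Bu2AlH (2.5 equiv), CH2Cl2, −78 → 0 °C
Reagents that add atoms: none
Why: Hydride reduction of the methyl benzoate to the benzylic alcohol, to which the aryl silyl ether and the aryl alkyl ethers are inert.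

Step 19
Reactants: 41 benzylic alcohol (name as in step 18)
Product: 42 (2R,3R)-2-[(2R,3R)-2-(2,4-dimethoxyphenyl)-3-(3,5-dimethoxyphenyl)-4-[tri(propan-2-yl)silyloxy]-2,3-dihydro-1-benzofuran-7-yl]-3-(3,5-dimethoxyphenyl)-4-methoxy-2,3-dihydro-1-benzofuran-6-carbaldehyde
Conditions: MnO2, CH2Cl2, rt
Reagents that add atoms: none
Why: MnO2 oxidation is selective for benzylic alcohols and stops at the aldehyde.

Step 20
Reactants: 42 aldehyde (name as in step 19); 43 diethyl (4-methoxybenzyl)phosphonate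
Product: 44 {[(2R,3R)-2-(2,4-dimethoxyphenyl)-3-(3,5-dimethoxyphenyl)-7-{(2R,3R)-3-(3,5-dimethoxyphenyl)-4-methoxy-6-[(E)-2-(4-methoxyphenyl)ethenyl]-2,3-dihydro-1-benzofuran-2-yl}-2,3-dihydro-1-benzofuran-4-yl]oxy}tri(propan-2-yl)silane
Conditions: KOt-Bu, THF, 0 °C → rt
Reagents that add atoms: none
Why: Horner–Wadsworth–Emmons olefination with a benzylphosphonate anion gives the (E)-stilbene, and the aldehyde has neither an α-hydrogen nor an epimerisable neighbour.

Step 21
Reactants: 44 stilbene silyl ether (name as in step 20)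
Product: 45 (2R,3R)-2-(2,4-dimethoxyphenyl)-3-(3,5-dimethoxyphenyl)-7-{(2R,3R)-3-(3,5-dimethoxyphenyl)-4-methoxy-6-[(E)-2-(4-methoxyphenyl)ethenyl]-2,3-dihydro-1-benzofuran-2-yl}-2,3-dihydro-1-benzofuran-4-ol
Conditions: n-Bu4NF, AcOH, THF, 0 °C
Reagents that add atoms: none
Why: Fluoride cleavage of the aryl silyl ether, buffered with acetic acid so that the phenoxide para to the benzylic ether carbon of dihydrobenzofuran 1 is not left as a free base.

Step 22
Reactants: 45 phenol octamethyl ether (name as in step 21)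
Product: 46 CNP0217875.2, (2R,3R)-2-(2,4-dihydroxyphenyl)-3-(3,5-dihydroxyphenyl)-7-{(2R,3R)-3-(3,5-dihydroxyphenyl)-4-hydroxy-6-[(E)-2-(4-hydroxyphenyl)ethenyl]-2,3-dihydro-1-benzofuran-2-yl}-2,3-dihydro-1-benzofuran-4-ol
Conditions: BBr3 (excess), CH2Cl2, −78 °C → rt; then MeOH, H2O
Reagents that add atoms: none
Why: Global Lewis-acid demethylation of the eight aryl methyl ethers with BBr3, the usual last step for permethylated resveratrol oligomers, started cold so that both dihydrobenzofuran rings and the stilbene should survive.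

**Compound list**

1 | 4-bromo-3,5-dihydroxybenzoic acid | OC(=O)c1cc(O)c(Br)c(O)c1 | starting material
2 | methyl 4-bromo-3,5-dihydroxybenzoate | COC(=O)c1cc(O)c(Br)c(O)c1 | intermediate
3 | methyl acrylate | C=CC(=O)OC | starting material
4 | methyl 3,5-dihydroxy-4-[(E)-3-methoxy-3-oxoprop-1-enyl]benzoate | COC(=O)/C=C/c1c(O)cc(cc1O)C(=O)OC | intermediate
5 | methyl 5-hydroxy-2-oxo-2H-chromene-7-carboxylate | O=C1C=Cc2c(O)cc(cc2O1)C(=O)OC | intermediate
6 | methyl 5-methoxy-2-oxo-2H-chromene-7-carboxylate | O=C1C=Cc2c(OC)cc(cc2O1)C(=O)OC | intermediate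
7 | 3,5-dimethoxyphenylboronic acid | COc1cc(OC)cc(B(O)O)c1 | starting material
8 | methyl (4R)-4-(3,5-dimethoxyphenyl)-5-methoxy-2-oxo-3,4-dihydro-2H-chromene-7-carboxylate | O=C1C[C@H](c2cc(OC)cc(OC)c2)c2c(OC)cc(cc2O1)C(=O)OC | intermediate
9 | lithium enolate of lactone 8 | [Li]OC1=C[C@H](c2cc(OC)cc(OC)c2)c2c(OC)cc(cc2O1)C(=O)OC | intermediate
10 | methyl (3S,4R)-3-bromo-4-(3,5-dimethoxyphenyl)-5-methoxy-2-oxo-3,4-dihydro-2H-chromene-7-carboxylate | O=C1[C@@H](Br)[C@H](c2cc(OC)cc(OC)c2)c2c(OC)cc(cc2O1)C(=O)OC | intermediate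
11 | sodium 2-[(1R,2S)-2-bromo-1-(3,5-dimethoxyphenyl)-3-methoxy-3-oxopropyl]-3-methoxy-5-(methoxycarbonyl)phenolate | COC(=O)[C@@H](Br)[C@H](c1cc(OC)cc(OC)c1)c1c(OC)cc(cc1[O-])C(=O)OC.[Na+] | intermediate
12 | dimethyl (2R,3R)-3-(3,5-dimethoxyphenyl)-4-methoxy-2,3-dihydro-1-benzofuran-2,6-dicarboxylate | COC(=O)c1cc(OC)c2c(c1)O[C@@H](C(=O)OC)[C@@H]2c1cc(OC)cc(OC)c1 | intermediate
13 | methyl (2R,3R)-3-(3,5-dimethoxyphenyl)-2-(hydroxymethyl)-4-methoxy-2,3-dihydro-1-benzofuran-6-carboxylate | COC(=O)c1cc(OC)c2c(c1)O[C@@H](CO)[C@@H]2c1cc(OC)cc(OC)c1 | intermediate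
14 | 1-(triphenylphosphoranylidene)propan-2-one | CC(=O)C=P(c1ccccc1)(c1ccccc1)c1ccccc1 | starting material
15 | methyl (2R,3R)-3-(3,5-dimethoxyphenyl)-2-formyl-4-methoxy-2,3-dihydro-1-benzofuran-6-carboxylate | COC(=O)c1cc(OC)c2c(c1)O[C@@H](C=O)[C@@H]2c1cc(OC)cc(OC)c1 | intermediate
16 | methyl (2S,3R)-3-(3,5-dimethoxyphenyl)-4-methoxy-2-[(E)-3-oxobut-1-enyl]-2,3-dihydro-1-benzofuran-6-carboxylate | COC(=O)c1cc(OC)c2c(c1)O[C@@H](/C=C/C(C)=O)[C@@H]2c1cc(OC)cc(OC)c1 | intermediate
17 | lithium cross-conjugated enolate of enone 16 | COC(=O)c1cc(OC)c2c(c1)O[C@@H](/C=C/C(=C)O[Li])[C@@H]2c1cc(OC)cc(OC)c1 | intermediate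
18 | methyl (2S,3R)-3-(3,5-dimethoxyphenyl)-4-methoxy-2-[(E)-6,6,6-trifluoro-3,5-dioxohex-1-enyl]-2,3-dihydro-1-benzofuran-6-carboxylate | COC(=O)c1cc(OC)c2c(c1)O[C@@H](/C=C/C(=O)CC(=O)C(F)(F)F)[C@@H]2c1cc(OC)cc(OC)c1 | intermediate
19 | methyl (2S,3R)-2-[(E)-4-diazo-3-oxobut-1-enyl]-3-(3,5-dimethoxyphenyl)-4-methoxy-2,3-dihydro-1-benzofuran-6-carboxylate | COC(=O)c1cc(OC)c2c(c1)O[C@@H](/C=C/C(=O)C=[N+]=[N-])[C@@H]2c1cc(OC)cc(OC)c1 | intermediate
20 | (3,5-dimethoxyphenyl)acetic acid | COc1cc(CC(=O)O)cc(OC)c1 | starting material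
21 | (S)-4-benzyl-1,3-oxazolidin-2-one | O=C1OC[C@H](Cc2ccccc2)N1 | starting material
22 | 2-(3,5-dimethoxyphenyl)acetic pivalic anhydride | COc1cc(CC(=O)OC(=O)C(C)(C)C)cc(OC)c1 | intermediate
23 | (4S)-4-benzyl-3-[2-(3,5-dimethoxyphenyl)acetyl]-1,3-oxazolidin-2-one | COc1cc(CC(=O)N2C(=O)OC[C@@H]2Cc2ccccc2)cc(OC)c1 | intermediate
24 | 2,4-dimethoxybenzaldehyde | COc1ccc(C=O)c(OC)c1 | starting material
25 | (Z)-dibutylboron enolate of imide 23 | CCCCB(CCCC)O/C(N1C(=O)OC[C@@H]1Cc1ccccc1)=C\c1cc(OC)cc(OC)c1 | intermediate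
26 | (4S)-4-benzyl-3-[(2S,3S)-3-(2,4-dimethoxyphenyl)-2-(3,5-dimethoxyphenyl)-3-hydroxypropanoyl]-1,3-oxazolidin-2-one | O=C(N1C(=O)OC[C@@H]1Cc1ccccc1)[C@@H](c1cc(OC)cc(OC)c1)[C@H](O)c1ccc(OC)cc1OC | intermediate
27 | (4S)-4-benzyl-3-[(2S,3S)-3-[tert-butyl(dimethyl)silyl]oxy-3-(2,4-dimethoxyphenyl)-2-(3,5-dimethoxyphenyl)propanoyl]-1,3-oxazolidin-2-one | O=C(N1C(=O)OC[C@@H]1Cc1ccccc1)[C@@H](c1cc(OC)cc(OC)c1)[C@H](O[Si](C)(C)C(C)(C)C)c1ccc(OC)cc1OC | intermediate
28 | (2R,3S)-3-[tert-butyl(dimethyl)silyl]oxy-3-(2,4-dimethoxyphenyl)-2-(3,5-dimethoxyphenyl)propan-1-ol | OC[C@@H](c1cc(OC)cc(OC)c1)[C@H](O[Si](C)(C)C(C)(C)C)c1ccc(OC)cc1OC | intermediate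
29 | (2S,3S)-3-[tert-butyl(dimethyl)silyl]oxy-3-(2,4-dimethoxyphenyl)-2-(3,5-dimethoxyphenyl)propanal | O=C[C@@H](c1cc(OC)cc(OC)c1)[C@H](O[Si](C)(C)C(C)(C)C)c1ccc(OC)cc1OC | intermediate
30 | tert-butyl{[(1S,2S)-4,4-dibromo-1-(2,4-dimethoxyphenyl)-2-(3,5-dimethoxyphenyl)but-3-enyl]oxy}dimethylsilane | BrC(Br)=C[C@@H](c1cc(OC)cc(OC)c1)[C@H](O[Si](C)(C)C(C)(C)C)c1ccc(OC)cc1OC | intermediate
31 | lithium acetylide of the side-chain alkyne | [Li]C#C[C@@H](c1cc(OC)cc(OC)c1)[C@H](O[Si](C)(C)C(C)(C)C)c1ccc(OC)cc1OC | intermediate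
32 | lithium ynolate of the side-chain alkyne | [Li]OC#C[C@@H](c1cc(OC)cc(OC)c1)[C@H](O[Si](C)(C)C(C)(C)C)c1ccc(OC)cc1OC | intermediate
33 | tert-butyl{[(1S,2R)-1-(2,4-dimethoxyphenyl)-2-(3,5-dimethoxyphenyl)-4-[tri(propan-2-yl)silyloxy]but-3-ynyl]oxy}dimethylsilane | CC(C)[Si](OC#C[C@@H](c1cc(OC)cc(OC)c1)[C@H](O[Si](C)(C)C(C)(C)C)c1ccc(OC)cc1OC)(C(C)C)C(C)C | intermediate
34 | vinylketene from 19 (dihydrobenzofuran 1 carrying an (E)-4-oxobuta-1,3-dienyl group at C2) | COC(=O)c1cc(OC)c2c(c1)O[C@@H](/C=C/C=C=O)[C@@H]2c1cc(OC)cc(OC)c1 | intermediate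
35 | 4-vinylcyclobutenone from 34 and 33 (2-side-chain, 3-silyloxy; ring CH centre unassigned) | COC(=O)c1cc(OC)c2c(c1)O[C@@H](/C=C/C3C(=O)C([C@@H](c4cc(OC)cc(OC)c4)[C@H](O[Si](C)(C)C(C)(C)C)c4ccc(OC)cc4OC)=C3O[Si](C(C)C)(C(C)C)C(C)C)[C@@H]2c1cc(OC)cc(OC)c1 | intermediate
36 | dienylketene from ring opening of 35 | COC(=O)c1cc(OC)c2c(c1)O[C@@H](/C=C/C=C(O[Si](C(C)C)(C(C)C)C(C)C)\C([C@@H](c3cc(OC)cc(OC)c3)[C@H](O[Si](C)(C)C(C)(C)C)c3ccc(OC)cc3OC)=C=O)[C@@H]2c1cc(OC)cc(OC)c1 | intermediate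
37 | cyclohexa-2,4-dienone from 6π closure of 36 (ring CH centre unassigned) | COC(=O)c1cc(OC)c2c(c1)O[C@@H](C3C=CC(O[Si](C(C)C)(C(C)C)C(C)C)=C([C@@H](c4cc(OC)cc(OC)c4)[C@H](O[Si](C)(C)C(C)(C)C)c4ccc(OC)cc4OC)C3=O)[C@@H]2c1cc(OC)cc(OC)c1 | intermediate
38 | methyl (2R,3R)-2-{3-[(1R,2S)-2-[tert-butyl(dimethyl)silyl]oxy-2-(2,4-dimethoxyphenyl)-1-(3,5-dimethoxyphenyl)ethyl]-2-hydroxy-4-[tri(propan-2-yl)silyloxy]phenyl}-3-(3,5-dimethoxyphenyl)-4-methoxy-2,3-dihydro-1-benzofuran-6-carboxylate | COC(=O)c1cc(OC)c2c(c1)O[C@@H](c3ccc(O[Si](C(C)C)(C(C)C)C(C)C)c([C@@H](c4cc(OC)cc(OC)c4)[C@H](O[Si](C)(C)C(C)(C)C)c4ccc(OC)cc4OC)c3O)[C@@H]2c1cc(OC)cc(OC)c1 | intermediate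
39 | benzylic cation from 38, drawn as its para-quinone methide oxocarbenium form | COC(=O)c1cc(OC)c2c(c1)O[C@@H](c3ccc(O[Si](C(C)C)(C(C)C)C(C)C)c([C@@H](c4cc(OC)cc(OC)c4)C=C4C=CC(=[O+]C)C=C4OC)c3O)[C@@H]2c1cc(OC)cc(OC)c1 | intermediate
40 | methyl (2R,3R)-2-[(2R,3R)-2-(2,4-dimethoxyphenyl)-3-(3,5-dimethoxyphenyl)-4-[tri(propan-2-yl)silyloxy]-2,3-dihydro-1-benzofuran-7-yl]-3-(3,5-dimethoxyphenyl)-4-methoxy-2,3-dihydro-1-benzofuran-6-carboxylate | COC(=O)c1cc(OC)c2c(c1)O[C@@H](c3ccc(O[Si](C(C)C)(C(C)C)C(C)C)c4c3O[C@@H](c3ccc(OC)cc3OC)[C@@H]4c3cc(OC)cc(OC)c3)[C@@H]2c1cc(OC)cc(OC)c1 | intermediate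
41 | 6-(hydroxymethyl) analogue of 40 | OCc1cc(OC)c2c(c1)O[C@@H](c3ccc(O[Si](C(C)C)(C(C)C)C(C)C)c4c3O[C@@H](c3ccc(OC)cc3OC)[C@@H]4c3cc(OC)cc(OC)c3)[C@@H]2c1cc(OC)cc(OC)c1 | intermediate
42 | 6-carbaldehyde analogue of 40 | O=Cc1cc(OC)c2c(c1)O[C@@H](c3ccc(O[Si](C(C)C)(C(C)C)C(C)C)c4c3O[C@@H](c3ccc(OC)cc3OC)[C@@H]4c3cc(OC)cc(OC)c3)[C@@H]2c1cc(OC)cc(OC)c1 | intermediate
43 | diethyl (4-methoxybenzyl)phosphonate | CCOP(=O)(Cc1ccc(OC)cc1)OCC | starting material
44 | (E)-stilbene octamethyl ether with ring C O-triisopropylsilyl | COc1ccc(/C=C/c2cc(OC)c3c(c2)O[C@@H](c2ccc(O[Si](C(C)C)(C(C)C)C(C)C)c4c2O[C@@H](c2ccc(OC)cc2OC)[C@@H]4c2cc(OC)cc(OC)c2)[C@@H]3c2cc(OC)cc(OC)c2)cc1 | intermediate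
45 | (E)-stilbene octamethyl ether with free ring C phenol | COc1ccc(/C=C/c2cc(OC)c3c(c2)O[C@@H](c2ccc(O)c4c2O[C@@H](c2ccc(OC)cc2OC)[C@@H]4c2cc(OC)cc(OC)c2)[C@@H]3c2cc(OC)cc(OC)c2)cc1 | intermediate
46 | CNP0217875.2 | Oc1ccc(/C=C/c2cc(O)c3c(c2)O[C@@H](c2ccc(O)c4c2O[C@@H](c2ccc(O)cc2O)[C@@H]4c2cc(O)cc(O)c2)[C@@H]3c2cc(O)cc(O)c2)cc1 | target

**Step count and risks**

Total steps: 22. Longest linear sequence: 16 (steps 1–9, 16–22, from compound 1); the siloxyalkyne branch is 6 steps (10–15).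

Steps most likely to fail:

1. Step 16. The [2+2] capture of the photogenerated vinylketene by the branched, crowded siloxyalkyne may be slow. The ketene could then be lost to dimerisation or to acylation of the product phenol, and light absorption by the many methoxyarenes may slow the Wolff step or degrade the product. Fallback: the same vinylketene is made thermally, so that the cycloaddition can run without light, at higher concentration and with the alkyne in excess. Setting out from alcohol 13, IBX oxidation as in step 8 but without ylide gives aldehyde 15. A Wittig reaction with the ylide from (2-carboxyethyl)triphenylphosphonium bromide and NaN(SiMe3)2 should give (E)-4-[(2S,3R)-3-(3,5-dimethoxyphenyl)-4-methoxy-6-(methoxycarbonyl)-2,3-dihydro-1-benzofuran-2-yl]but-3-enoic acid F1 (the alkene geometry is lost on aromatisation, so a mixture is tolerable). Oxalyl chloride with catalytic DMF gives the acid chloride F2. Slow addition of Et3N to F2 and 33 in toluene, rt then 80 °C, generates vinylketene 34 by dehydrochlorination, which continues through 35, 36 and 37 to phenol 38, where the route is rejoined.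

2. Step 4. Aryl transfer from rhodium to C4 may be slow because of the peri methoxy group, so that protodeboronation of 7 and hydrolytic opening of the lactone outrun the addition, or facial discrimination may drop. Fallback: the stereocentre is set by delivery of hydride instead of aryl. Setting out from coumarin 6 and boronic acid 7, oxidative Heck arylation (Pd(OAc)2, 1,10-phenanthroline, O2, DMF, 80 °C) gives methyl 4-(3,5-dimethoxyphenyl)-5-methoxy-2-oxo-2H-chromene-7-carboxylate F3; this creates no stereocentre and can be forced. Asymmetric conjugate reduction with copper hydride (Cu(OAc)2, the DTBM-SEGPHOS enantiomer chosen for the (4R) product, diethoxymethylsilane, t-BuOH, toluene) should stop at methyl (4R)-4-(3,5-dimethoxyphenyl)-2-hydroxy-5-methoxy-3,4-dihydro-2H-chromene-7-carboxylate F4. Oxidation of this lactol (PhI(OAc)2, cat. TEMPO, CH2Cl2) returns lactone 8.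

3. Step 14. The α-aryl aldehyde may epimerise, or lose silanol by β-elimination, before it is olefinated, which would erode the configuration of the future C3 of furan ring 2. Fallback: the aldehyde is avoided and the ynolate is reached by rearrangement of an ester. Setting out from silyl ether 27, transesterification with MeOMgBr (MeOH/CH2Cl2, 0 °C) gives methyl (2S,3S)-3-[tert-butyl(dimethyl)silyl]oxy-3-(2,4-dimethoxyphenyl)-2-(3,5-dimethoxyphenyl)propanoate F5. Kowalski homologation (LiCHBr2 from CH2Br2 and lithium 2,2,6,6-tetramethylpiperidide, THF, −78 °C, then LiN(SiMe3)2) gives lithium (3S,4S)-1,1-dibromo-4-[tert-butyl(dimethyl)silyl]oxy-4-(2,4-dimethoxyphenyl)-3-(3,5-dimethoxyphenyl)but-1-en-2-olate F6. n-BuLi with warming then triggers bromine–lithium exchange and 1,2-shift of the chiral carbon with retention to lithium ynolate 32, which is silylated with i-Pr3SiOTf to siloxyalkyne 33.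

**Further compounds**

F1 | step 16 | (E)-4-[(2S,3R)-3-(3,5-dimethoxyphenyl)-4-methoxy-6-(methoxycarbonyl)-2,3-dihydro-1-benzofuran-2-yl]but-3-enoic acid | COC(=O)c1cc(OC)c2c(c1)O[C@@H](/C=C/CC(=O)O)[C@@H]2c1cc(OC)cc(OC)c1
F2 | step 16 | (E)-4-[(2S,3R)-3-(3,5-dimethoxyphenyl)-4-methoxy-6-(methoxycarbonyl)-2,3-dihydro-1-benzofuran-2-yl]but-3-enoyl chloride | COC(=O)c1cc(OC)c2c(c1)O[C@@H](/C=C/CC(=O)Cl)[C@@H]2c1cc(OC)cc(OC)c1
F3 | step 4 | methyl 4-(3,5-dimethoxyphenyl)-5-methoxy-2-oxo-2H-chromene-7-carboxylate | O=C1C=C(c2cc(OC)cc(OC)c2)c2c(OC)cc(cc2O1)C(=O)OC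
F4 | step 4 | methyl (4R)-4-(3,5-dimethoxyphenyl)-2-hydroxy-5-methoxy-3,4-dihydro-2H-chromene-7-carboxylate (lactol, C2 unassigned) | OC1C[C@H](c2cc(OC)cc(OC)c2)c2c(OC)cc(cc2O1)C(=O)OC
F5 | step 14 | methyl (2S,3S)-3-[tert-butyl(dimethyl)silyl]oxy-3-(2,4-dimethoxyphenyl)-2-(3,5-dimethoxyphenyl)propanoate | COC(=O)[C@@H](c1cc(OC)cc(OC)c1)[C@H](O[Si](C)(C)C(C)(C)C)c1ccc(OC)cc1OC
F6 | step 14 | lithium (3S,4S)-1,1-dibromo-4-[tert-butyl(dimethyl)silyl]oxy-4-(2,4-dimethoxyphenyl)-3-(3,5-dimethoxyphenyl)but-1-en-2-olate | [Li]OC(=C(Br)Br)[C@@H](c1cc(OC)cc(OC)c1)[C@H](O[Si](C)(C)C(C)(C)C)c1ccc(OC)cc1OC
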